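**Retrosynthetic overview**
- The sulfate sits on the phenol oxygen ortho to the benzylic CH2, so the last operations are O‑sulfation of that phenol, CHO → CH2OH and O‑debenzylation.
- Key disconnection: the C11–aryl bond is made by an aromatic Claisen rearrangement of an aryl ether of a tertiary 8‑hydroxy‑9(11)‑methylidene decalin; the same event creates the tetrasubstituted C8=C9 alkene and frees the oxygen that will carry the sulfate.
- The ether comes from SNAr of the tertiary allylic alkoxide on 3‑(benzyloxy)‑4‑fluorobenzaldehyde; the alcohol comes from a cis‑decalin enone by reductive α‑hydroxylation and methylenation.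
- The cis‑decalin comes from (S)‑carvone: butenylation then methylation at the α′‑carbon, ring‑closing metathesis onto the isopropenyl group, and hydromethylation for the second C4 methyl.
- Ring order: ring B is bought (carvone, C5 stereocentre); C10 is set by methylation anti to isopropenyl; ring A is closed second; the arene is bought and attached last.

Assumptions: C1–C11 in the text are drimane locants of the target decalin (C8=C9 alkene, C10 quaternary, C5 ring‑fusion CH, C11 benzylic CH2); the target is read as the cis‑fused (5R,10S) decalin that its SMILES encodes; 13 is bought as such; the target is delivered as the drawn hydrogen sulfate by protonating its sodium salt.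

**Route**

Step 1
Reactants: 1 (S)-(+)-carvone [(5S)-2-methyl-5-(prop-1-en-2-yl)cyclohex-2-en-1-one]; 2 4-iodobut-1-ene
Product: 4 (5S)-6-(but-3-en-1-yl)-2-methyl-5-(prop-1-en-2-yl)cyclohex-2-en-1-one (both C6 epimers), via lithium dienolate 3 (not isolated)
Conditions: LiN(iPr)2, THF, −78 °C; then 2, DMPU, −78 → −20 °C
Reagents that add atoms: none
Why: Kinetic α′‑deprotonation gives the cross‑conjugated dienolate, which is C‑alkylated by the primary iodide (enolate alkylation, SN2); the new C6 centre is left as a mixture because it is re‑enolised in step 2.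

Step 2
Reactants: 4
Product: 6 (5R,6S)-6-(but-3-en-1-yl)-2,6-dimethyl-5-(prop-1-en-2-yl)cyclohex-2-en-1-one, via lithium dienolate 5 (not isolated)
Conditions: LiN(iPr)2, THF, −78 °C; then MeI, −78 → 0 °C
Reagents that add atoms: iodomethane, CI
Why: Enolate alkylation in which MeI attacks the tetrasubstituted enolate anti to the pseudoaxial isopropenyl group on the bought C5 centre, so methyl ends trans and the butenyl chain cis to isopropenyl, which fixes C10 (S) and the later cis ring fusion.

Step 3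
Reactants: 6
Product: 7 (4aR,8aS)-2,5,8a-trimethyl-4a,7,8,8a-tetrahydronaphthalen-1(4H)-one
Conditions: second-generation Grubbs catalyst RuCl2(=CHPh)(PCy3)(H2IMes) (5 mol %), CH2Cl2, 40 °C
Reagents that add atoms: none
Why: Ring‑closing olefin metathesis between the terminal butenyl alkene and the cis‑disposed isopropenyl group closes ring A as a cis‑fused trisubstituted cyclohexene without touching a stereocentre or the conjugated enone.

Step 4
Reactants: 7
Product: 9 (4aR,8aS)-2,5,5,8a-tetramethyl-4a,5,6,7,8,8a-hexahydronaphthalen-1(4H)-one, via N-alkyl-N′-tosylhydrazine 8 (not isolated)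
Conditions: Fe(acac)3 (30 mol %), PhSiH3, TsNHNH2, aq. CH2O, THF/MeOH, rt; then Et3N, MeOH, 65 °C
Reagents that add atoms: formaldehyde p-toluenesulfonylhydrazone (formed in the flask from TsNHNH2 and CH2O), C=NNS(=O)(=O)c1ccc(C)cc1
Why: Markovnikov metal‑hydride hydrogen‑atom transfer to the ring‑A alkene gives the tertiary C4 radical, which adds to the hydrazone carbon, and loss of sulfinate and N2 from 8 leaves the second methyl (olefin hydromethylation) without forming a stereocentre or reducing the electron‑poor enone.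

Step 5
Reactants: 9
Product: 11 (4aR,8aS)-2-hydroxy-2,5,5,8a-tetramethyl-3,4,4a,5,6,7,8,8a-octahydronaphthalen-1(2H)-one (both C2 epimers), via tertiary hydroperoxide 10 (not isolated)
Conditions: Mn(dpm)3 (3 mol %), PhSiH3, O2 (1 atm), iPrOH/CH2Cl2, 0 °C; then P(OEt)3
Reagents that add atoms: dioxygen, O=O
Why: Mukaiyama‑type reductive α‑hydroxylation of the enone (hydrogen‑atom transfer to the β‑carbon, O2 capture at C8, phosphite reduction of the hydroperoxide); the C8 configuration is irrelevant because C8 becomes sp2 in step 8.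

Step 6
Reactants: 11
Product: 12 (4aR,8aS)-2,5,5,8a-tetramethyl-1-methylidenedecahydronaphthalen-2-ol (both C2 epimers)
Conditions: Tebbe reagent Cp2Ti(μ-Cl)(μ-CH2)AlMe2 (3 equiv), pyridine, THF/toluene, −40 °C → rt; aq. NaOH
Reagents that add atoms: Tebbe reagent, C[Al-]1(C)C[Ti](C2C=CC=C2)(C2C=CC=C2)[Cl+]1
Why: Tebbe methylenation (titanium methylidene, oxatitanacyclobutane, cycloreversion) is chosen for this doubly α‑branched ketone because it is non‑basic and cold enough to avoid α‑ketol rearrangement; one extra equivalent is held by the tertiary OH and released on work‑up.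

Step 7
Reactants: 12; 13 3-(benzyloxy)-4-fluorobenzaldehyde
Product: 15 3-(benzyloxy)-4-{[(4aR,8aS)-2,5,5,8a-tetramethyl-1-methylidenedecahydronaphthalen-2-yl]oxy}benzaldehyde (both C2 epimers), via potassium alkoxide 14 (not isolated)
Conditions: KH, THF, 0 °C; then 13, 18-crown-6 (cat.), 0 °C → rt
Reagents that add atoms: none
Why: Nucleophilic aromatic substitution (SNAr) in which the tertiary allylic alkoxide displaces fluoride para to the formyl group, giving the tertiary aryl ether with the C8–O bond intact and no ionisation of the allylic alcohol.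

Step 8
Reactants: 15
Product: 17 3-(benzyloxy)-4-hydroxy-5-{[(4aR,8aS)-2,5,5,8a-tetramethyl-3,4,4a,5,6,7,8,8a-octahydronaphthalen-1-yl]methyl}benzaldehyde, via ortho-dienone 16 (not isolated)
Conditions: PhNEt2, 150 °C
Reagents that add atoms: none
Why: Aromatic Claisen rearrangement ([3,3]‑sigmatropic) joins C11 to the only free ortho carbon, moves the alkene into the tetrasubstituted C8=C9 position and, after tautomerisation of 16, frees the phenol that will be sulfated; both C8 epimers converge and C5 and C10 are untouched.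

Step 9
Reactants: 17
Product: 19 sodium 2-(benzyloxy)-4-formyl-6-{[(4aR,8aS)-2,5,5,8a-tetramethyl-3,4,4a,5,6,7,8,8a-octahydronaphthalen-1-yl]methyl}phenyl sulfate, via pyridinium aryl sulfate 18 (not isolated)
Conditions: SO3·pyridine, pyridine, 45 °C; then aq. NaHCO3
Reagents that add atoms: sulfur trioxide–pyridine complex, [O-]S(=O)(=O)[n+]1ccccc1; sodium hydrogen carbonate, [Na+].OC([O-])=O
Why: O‑sulfation of the only free hydroxyl (the other catechol oxygen is benzylated and the future CH2OH is still an aldehyde), so the sulfate position is fixed by the Claisen step.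

Step 10
Reactants: 19
Product: 20 sodium 2-(benzyloxy)-4-(hydroxymethyl)-6-{[(4aR,8aS)-2,5,5,8a-tetramethyl-3,4,4a,5,6,7,8,8a-octahydronaphthalen-1-yl]methyl}phenyl sulfate
Conditions: NaBH4, MeOH, 0 °C
Reagents that add atoms: none
Why: Chemoselective borohydride reduction of the aldehyde to the benzylic alcohol; the aryl sulfate anion and the tetrasubstituted alkene are inert to hydride.

Step 11
Reactants: 20
Product: 22 2-hydroxy-4-(hydroxymethyl)-6-{[(4aR,8aS)-2,5,5,8a-tetramethyl-3,4,4a,5,6,7,8,8a-octahydronaphthalen-1-yl]methyl}phenyl hydrogen sulfate, via sodium salt 21 (not isolated)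
Conditions: H2 (1 atm), Pd/C, MeOH, rt; filter; then aq. HCl (1.0 equiv), 0 °C, reversed-phase (C18) desalting
Reagents that add atoms: none
Why: Hydrogenolysis of the benzyl ether under neutral conditions leaves the hindered tetrasubstituted alkene, the sulfate salt and the benzylic alcohol intact, and cold stoichiometric protonation gives the hydrogen sulfate.

**Compound list**
1 | (S)-(+)-carvone, (5S)-2-methyl-5-(prop-1-en-2-yl)cyclohex-2-en-1-one | CC1=CC[C@H](C(C)=C)CC1=O | starting material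
2 | 4-iodobut-1-ene | C=CCCI | starting material
3 | lithium (3S)-6-methyl-3-(prop-1-en-2-yl)cyclohexa-1,5-dien-1-olate | CC1=CC[C@H](C(C)=C)C=C1[O-].[Li+] | intermediate
4 | (5S)-6-(but-3-en-1-yl)-2-methyl-5-(prop-1-en-2-yl)cyclohex-2-en-1-one, C6 epimers | CC1=CC[C@H](C(C)=C)C(CCC=C)C1=O | intermediate
5 | lithium (3R)-2-(but-3-en-1-yl)-6-methyl-3-(prop-1-en-2-yl)cyclohexa-1,5-dien-1-olate | CC1=CC[C@H](C(C)=C)C(CCC=C)=C1[O-].[Li+] | intermediate
6 | (5R,6S)-6-(but-3-en-1-yl)-2,6-dimethyl-5-(prop-1-en-2-yl)cyclohex-2-en-1-one | CC1=CC[C@H](C(C)=C)[C@](C)(CCC=C)C1=O | intermediate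
7 | (4aR,8aS)-2,5,8a-trimethyl-4a,7,8,8a-tetrahydronaphthalen-1(4H)-one | CC1=CC[C@@H]2C(C)=CCC[C@]2(C)C1=O | intermediate
8 | N′-{[(4aS,8aR)-1,4a,6-trimethyl-5-oxo-1,2,3,4,4a,5,8,8a-octahydronaphthalen-1-yl]methyl}-4-methylbenzenesulfonohydrazide, C1 epimers | CC1=CC[C@@H]2C(C)(CNNS(=O)(=O)c3ccc(C)cc3)CCC[C@]2(C)C1=O | intermediate
9 | (4aR,8aS)-2,5,5,8a-tetramethyl-4a,5,6,7,8,8a-hexahydronaphthalen-1(4H)-one | CC1=CC[C@@H]2C(C)(C)CCC[C@]2(C)C1=O | intermediate
10 | (4aR,8aS)-2-hydroperoxy-2,5,5,8a-tetramethyl-3,4,4a,5,6,7,8,8a-octahydronaphthalen-1(2H)-one, C2 epimers | CC1(OO)CC[C@@H]2C(C)(C)CCC[C@]2(C)C1=O | intermediate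
11 | (4aR,8aS)-2-hydroxy-2,5,5,8a-tetramethyl-3,4,4a,5,6,7,8,8a-octahydronaphthalen-1(2H)-one, C2 epimers | CC1(O)CC[C@@H]2C(C)(C)CCC[C@]2(C)C1=O | intermediate
12 | (4aR,8aS)-2,5,5,8a-tetramethyl-1-methylidenedecahydronaphthalen-2-ol, C2 epimers | CC1(O)CC[C@@H]2C(C)(C)CCC[C@]2(C)C1=C | intermediate
13 | 3-(benzyloxy)-4-fluorobenzaldehyde | O=Cc1ccc(F)c(OCc2ccccc2)c1 | starting material
14 | potassium (4aR,8aS)-2,5,5,8a-tetramethyl-1-methylidenedecahydronaphthalen-2-olate | CC1([O-])CC[C@@H]2C(C)(C)CCC[C@]2(C)C1=C.[K+] | intermediate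
15 | 3-(benzyloxy)-4-{[(4aR,8aS)-2,5,5,8a-tetramethyl-1-methylidenedecahydronaphthalen-2-yl]oxy}benzaldehyde, C2 epimers | CC1(Oc2ccc(C=O)cc2OCc2ccccc2)CC[C@@H]2C(C)(C)CCC[C@]2(C)C1=C | intermediate
16 | 5-(benzyloxy)-4-oxo-3-{[(4aR,8aS)-2,5,5,8a-tetramethyl-3,4,4a,5,6,7,8,8a-octahydronaphthalen-1-yl]methyl}cyclohexa-1,5-diene-1-carbaldehyde (dienone tautomer of 17) | CC1=C(CC2C=C(C=O)C=C(OCc3ccccc3)C2=O)[C@@]2(C)CCCC(C)(C)[C@H]2CC1 | intermediate
17 | 3-(benzyloxy)-4-hydroxy-5-{[(4aR,8aS)-2,5,5,8a-tetramethyl-3,4,4a,5,6,7,8,8a-octahydronaphthalen-1-yl]methyl}benzaldehyde | CC1=C(Cc2cc(C=O)cc(OCc3ccccc3)c2O)[C@@]2(C)CCCC(C)(C)[C@H]2CC1 | intermediate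
18 | pyridinium 2-(benzyloxy)-4-formyl-6-{[(4aR,8aS)-2,5,5,8a-tetramethyl-3,4,4a,5,6,7,8,8a-octahydronaphthalen-1-yl]methyl}phenyl sulfate | CC1=C(Cc2cc(C=O)cc(OCc3ccccc3)c2OS(=O)(=O)[O-])[C@@]2(C)CCCC(C)(C)[C@H]2CC1.c1cc[nH+]cc1 | intermediate
19 | sodium 2-(benzyloxy)-4-formyl-6-{[(4aR,8aS)-2,5,5,8a-tetramethyl-3,4,4a,5,6,7,8,8a-octahydronaphthalen-1-yl]methyl}phenyl sulfate | CC1=C(Cc2cc(C=O)cc(OCc3ccccc3)c2OS(=O)(=O)[O-])[C@@]2(C)CCCC(C)(C)[C@H]2CC1.[Na+] | intermediate
20 | sodium 2-(benzyloxy)-4-(hydroxymethyl)-6-{[(4aR,8aS)-2,5,5,8a-tetramethyl-3,4,4a,5,6,7,8,8a-octahydronaphthalen-1-yl]methyl}phenyl sulfate | CC1=C(Cc2cc(CO)cc(OCc3ccccc3)c2OS(=O)(=O)[O-])[C@@]2(C)CCCC(C)(C)[C@H]2CC1.[Na+] | intermediate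
21 | sodium 2-hydroxy-4-(hydroxymethyl)-6-{[(4aR,8aS)-2,5,5,8a-tetramethyl-3,4,4a,5,6,7,8,8a-octahydronaphthalen-1-yl]methyl}phenyl sulfate | CC1=C(Cc2cc(CO)cc(O)c2OS(=O)(=O)[O-])[C@@]2(C)CCCC(C)(C)[C@H]2CC1.[Na+] | intermediate
22 | 2-hydroxy-4-(hydroxymethyl)-6-{[(4aR,8aS)-2,5,5,8a-tetramethyl-3,4,4a,5,6,7,8,8a-octahydronaphthalen-1-yl]methyl}phenyl hydrogen sulfate | CC1=C(Cc2cc(CO)cc(O)c2OS(=O)(=O)O)[C@@]2(C)CCCC(C)(C)[C@H]2CC1 | target

**Step count and risks**

Total steps: 11. Longest linear sequence: 11 (1 → 22; 2 and 13 are bought and enter at steps 1 and 7).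

Steps most likely to fail:

Step 4 (iron‑mediated hydromethylation next to a ring‑fusion carbon with an enone present). If radical capture by the hydrazone is poor, the fallback sets out from 7 and comes back at 11, bypassing 9. Et2Zn/CH2I2 cyclopropanates the electron‑rich ring‑A alkene to the cyclopropane F1. Hydrogenolysis (H2, PtO2, AcOH) opens the less hindered CH2–CH bond to the gem‑dimethyl group and saturates the enone C=C, giving the saturated ketone F2; any over‑reduced alcohol is re‑oxidised with Dess–Martin periodinane. Its only possible enolate (KN(SiMe3)2, THF, −78 °C) is hydroxylated with 2‑(phenylsulfonyl)‑3‑phenyloxaziridine to return to ketol 11.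

Step 6 (methylenation of a ketone flanked by a quaternary carbon and a tertiary carbinol). If the titanium methylidene does not engage the carbonyl, the fallback sets out from 11 and comes back at 12 by a Peterson olefination. Excess Me3SiCH2Li with CeCl3 in THF adds to the ketone to give the β‑hydroxysilane diol F3. KH in THF then effects syn‑elimination of silanolate to give 12.

Step 7 (SNAr of a hindered tertiary alkoxide on an aldehyde‑bearing fluoroarene). The alkoxide may add to the formyl group or react too slowly. The fallback sets out from 12 and comes back at 15. Commercial 4‑fluoro‑3‑hydroxybenzonitrile is benzylated (BnBr, K2CO3, DMF) to 3‑(benzyloxy)‑4‑fluorobenzonitrile F4, a stronger SNAr acceptor with no electrophilic carbonyl. Alkoxide 14 (from 12 and KN(SiMe3)2 in THF) displaces its fluoride to give the nitrile ether F5. Reduction with iBu2AlH at −78 °C and buffered hydrolysis of the aldimine (aq. potassium sodium tartrate KNaC4H4O6, wet silica) unmasks the aldehyde and gives 15.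

Further compounds
F1 | step 4 | (4aR,8aS)-2,5,8a-trimethyl-5,6-methano-4a,5,6,7,8,8a-hexahydronaphthalen-1(4H)-one (cyclopropane across C5–C6 of 7, either face) | CC1=CC[C@@H]2C3(C)CC3CC[C@]2(C)C1=O
F2 | step 4 | (4aR,8aS)-2,5,5,8a-tetramethyl-3,4,4a,5,6,7,8,8a-octahydronaphthalen-1(2H)-one, C2 epimers | CC1CC[C@@H]2C(C)(C)CCC[C@]2(C)C1=O
F3 | step 6 | (4aR,8aS)-2,5,5,8a-tetramethyl-1-[(trimethylsilyl)methyl]decahydronaphthalene-1,2-diol, C1/C2 diastereomers | CC1(O)CC[C@@H]2C(C)(C)CCC[C@]2(C)C1(O)C[Si](C)(C)C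
F4 | step 7 | 3-(benzyloxy)-4-fluorobenzonitrile | N#Cc1ccc(F)c(OCc2ccccc2)c1
F5 | step 7 | 3-(benzyloxy)-4-{[(4aR,8aS)-2,5,5,8a-tetramethyl-1-methylidenedecahydronaphthalen-2-yl]oxy}benzonitrile, C2 epimers | CC1(Oc2ccc(C#N)cc2OCc2ccccc2)CC[C@@H]2C(C)(C)CCC[C@]2(C)C1=C
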